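Ring numbering: C1 carries CH2OH (C7), C2 is the ketone, C3 bears O3 (epoxy ester), C4 the isopropyl group (methine C8), C5 bears O5 (angelate), C6 is the vinyl CH. O5 and C8 are cis on the adjacent carbons C5 and C4 of the cyclohexenone ring, and O3 is trans to C8. The route therefore cuts C4–C8 and C3–O3 together. The precursor is the O5 bromoacetal of (R)-4-hydroxycyclohex-2-enone, carrying a 2-bromoprop-2-yl unit on the acetal carbon. One radical operation closes a temporary cis-fused oxolane (5-exo onto C4) and caps C3 with TEMPO on the opposite face, setting C4 and C3 from C5. The acetal carbon is excised later, leaving isopropyl.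

Key step: step 3

Assumption 1: (4R)-4-hydroxycyclohex-2-en-1-one (3) is used as the purchased enantiopure building block; it supplies C5 and, through the key step, the other ring stereocentres.
Assumption 2: the acetal carbon of 4, 6, 7, 8 and 9 (and the lactol carbon of 10) forms as both epimers; one epimer is drawn and named, and both serve because this carbon is excised in step 7.

Step 1
Reactants: 1 1,1-diethoxy-2-methylpropane
Product: 2 1-ethoxy-2-methylprop-1-ene
Conditions: KHSO4 (cat.), neat, 150 °C, distil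
Reagents that add atoms: none
Why: Acid-catalysed 1,2-elimination of ethanol from the acetal (enol ether synthesis by acetal cracking) should give the trisubstituted enol ether, the equilibrium being pulled by distilling off the volatile products.

Step 2
Reactants: 2 1-ethoxy-2-methylprop-1-ene; 3 (4R)-4-hydroxycyclohex-2-en-1-one
Product: 4 (4R)-4-[(1S)-2-bromo-1-ethoxy-2-methylpropoxy]cyclohex-2-en-1-one
Conditions: NBS, CH2Cl2, −40 → 0 °C
Reagents that add atoms: N-bromosuccinimide, O=C1CCC(=O)N1Br
Why: Ueno–Stork haloacetalization, in which NBS brominates the electron-rich enol ether at its dimethyl-substituted carbon and the resulting oxocarbenium ion is captured by the C5 hydroxyl of 3, leaves the C5 stereocentre untouched and gives the acetal carbon as both epimers.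

Step 3
Reactants: 4 (4R)-4-[(1S)-2-bromo-1-ethoxy-2-methylpropoxy]cyclohex-2-en-1-one; 5 TEMPO (2,2,6,6-tetramethylpiperidin-1-oxyl)
Product: 7 (2S,3aR,4S,7aR)-2-ethoxy-3,3-dimethyl-4-[(2,2,6,6-tetramethylpiperidin-1-yl)oxy]hexahydro-1-benzofuran-5(4H)-one, via uncyclized tertiary alkoxyamine 6 (not isolated)
Conditions: Bu3SnH (syringe pump), 5 (excess), PhCl, 80 °C; then 120 °C
Reagents that add atoms: none
Why: Bu3SnH is oxidized by TEMPO to the stannyl radical, which abstracts bromine from 4; the nucleophilic tertiary radical at C8, held on O5 by the acetal carbon, adds to C4, the electron-poor β-carbon of the enone, and the α-keto radical left at C3 couples with a second TEMPO to form the C3–O bond. The closest known reaction type is the Ueno–Stork haloacetal radical cyclization onto a cyclic enone, combined with tin hydride/nitroxide cyclization–trapping of organic halides. The oxolane (C8, acetal carbon, O5, C5, C4) closes in the 5-exo-trig mode, favoured over 6-endo attack at C3 by both polarity and geometry. C4 is set by the tether, because a five-membered ring fused to the six-membered ring can only form cis, so C8 arrives on the O5 face; C3 is set by the bicycle, TEMPO approaching the convex face anti to the C8 gem-dimethyl group, and because the C3–ON bond α to the ketone is thermally reversible the trans arrangement is also the equilibrium outcome. The step needs ring closure to win over direct capping of the tertiary radical: the matched polarity makes closure fast, and prematurely capped material 6 should homolyse again in the final heating period (persistent radical effect) and be funnelled to 7.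

Step 4
Reactants: 7 (2S,3aR,4S,7aR)-2-ethoxy-3,3-dimethyl-4-[(2,2,6,6-tetramethylpiperidin-1-yl)oxy]hexahydro-1-benzofuran-5(4H)-one
Product: 8 (2S,3aS,4S,7aR)-2-ethoxy-4-hydroxy-3,3-dimethylhexahydro-1-benzofuran-5(4H)-one
Conditions: Zn, AcOH, THF, rt
Reagents that add atoms: none
Why: Reductive N–O cleavage of the alkoxyamine by zinc in acetic acid (dissolving-metal N–O reduction) should free the C3 hydroxyl without touching the C3, C4 or C5 centres, the ketone or the acetal (the 3a descriptor changes only through a priority change).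

Step 5
Reactants: 8 (2S,3aS,4S,7aR)-2-ethoxy-4-hydroxy-3,3-dimethylhexahydro-1-benzofuran-5(4H)-one
Product: 9 (2S,3aR,4S,7aR)-4-{[tert-butyl(dimethyl)silyl]oxy}-2-ethoxy-3,3-dimethylhexahydro-1-benzofuran-5(4H)-one
Conditions: TBSCl, imidazole, DMAP (cat.), DMF, 40 °C
Reagents that add atoms: tert-butyl(chloro)dimethylsilane, CC(C)(C)[Si](C)(C)Cl
Why: Silyl ether protection of the secondary alcohol masks O3, so that O3 and O5 stay distinguishable and the α-ketol cannot isomerize during the heating and strong-base steps that follow.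

Step 6
Reactants: 9 (2S,3aR,4S,7aR)-4-{[tert-butyl(dimethyl)silyl]oxy}-2-ethoxy-3,3-dimethylhexahydro-1-benzofuran-5(4H)-one
Product: 10 (3aR,4S,7aR)-4-{[tert-butyl(dimethyl)silyl]oxy}-2-hydroxy-3,3-dimethylhexahydro-1-benzofuran-5(4H)-one (both anomers)
Conditions: AcOH/THF/H2O (3:1:1), 45 °C
Reagents that add atoms: water, O
Why: Acid-catalysed acetal hydrolysis through the cyclic oxocarbenium ion should exchange ethoxy for hydroxyl, while the hindered secondary silyl ether survives the weak acid.

Step 7
Reactants: 10 (3aR,4S,7aR)-4-{[tert-butyl(dimethyl)silyl]oxy}-2-hydroxy-3,3-dimethylhexahydro-1-benzofuran-5(4H)-one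
Product: 12 (2S,3R,4R)-2-{[tert-butyl(dimethyl)silyl]oxy}-4-hydroxy-3-(propan-2-yl)cyclohexan-1-one, via open-chain hydroxy aldehyde 11 (not isolated)
Conditions: RhCl(PPh3)3 (1.2 equiv), PhCN, 130 °C
Reagents that add atoms: none
Why: Tsuji–Wilkinson decarbonylation, in which the lactol reacts through its ring-opened tautomer 11, whose formyl C–H adds to monovalent rhodium before CO extrusion and C8–H reductive elimination, should turn the CMe2–CHO unit into the isopropyl group and release O5–H without involving any stereocentre.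

Step 8
Reactants: 12 (2S,3R,4R)-2-{[tert-butyl(dimethyl)silyl]oxy}-4-hydroxy-3-(propan-2-yl)cyclohexan-1-one
Product: 15 (4R,5R,6S)-6-{[tert-butyl(dimethyl)silyl]oxy}-4-hydroxy-5-(propan-2-yl)cyclohex-2-en-1-one, via bis-silyl enol ether 13 (not isolated), via O5-trimethylsilyl enone 14 (not isolated)
Conditions: LiN(iPr)2 (2.3 equiv), Me3SiCl, THF, −78 °C; then Pd(OAc)2, MeCN, rt; then citric acid, MeOH, 0 °C
Reagents that add atoms: none
Why: Saegusa–Ito oxidation, in which O5 is silylated in situ and kinetic deprotonation takes place at the unhindered C1 methylene (C3 is shielded by its silyl ether and the isopropyl group), should give the palladium enolate toward C1 and, by β-hydride elimination, the C1=C6 enone, after which mild acidic methanolysis removes the labile O5 trimethylsilyl group.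

Step 9
Reactants: 15 (4R,5R,6S)-6-{[tert-butyl(dimethyl)silyl]oxy}-4-hydroxy-5-(propan-2-yl)cyclohex-2-en-1-one; 16 angelic acid, (2Z)-2-methylbut-2-enoic acid
Product: 18 (1R,5S,6R)-5-{[tert-butyl(dimethyl)silyl]oxy}-4-oxo-6-(propan-2-yl)cyclohex-2-en-1-yl (2Z)-2-methylbut-2-enoate, via angelic mixed anhydride 17 (not isolated)
Conditions: 16, 2,4,6-Cl3C6H2COCl, Et3N, PhMe, rt; then 15, 80 °C
Reagents that add atoms: none
Why: Yamaguchi esterification through mixed anhydride 17, run without a nucleophilic amine catalyst so that the Z double bond of the angeloyl group is not isomerized, should acylate the only free hydroxyl (O5) with retention at C5.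

Step 10
Reactants: 18 (1R,5S,6R)-5-{[tert-butyl(dimethyl)silyl]oxy}-4-oxo-6-(propan-2-yl)cyclohex-2-en-1-yl (2Z)-2-methylbut-2-enoate
Product: 19 (1R,5S,6S)-5-hydroxy-4-oxo-6-(propan-2-yl)cyclohex-2-en-1-yl (2Z)-2-methylbut-2-enoate
Conditions: HF·pyridine, THF, 0 °C → rt
Reagents that add atoms: none
Why: Fluoride-mediated silyl ether cleavage, driven by the Si–F bond, should free O3–H without affecting the enone or the angelate (the 6 descriptor changes only through a priority change).

Step 11
Reactants: 16 angelic acid, (2Z)-2-methylbut-2-enoic acid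
Product: 20 (2Z)-2-methylbut-2-en-1-ol
Conditions: LiAlH4, Et2O, 0 °C → rt
Reagents that add atoms: none
Why: Hydride reduction of the carboxylic acid to the primary alcohol with LiAlH4 should leave the trisubstituted double bond and its Z geometry intact.

Step 12
Reactants: 20 (2Z)-2-methylbut-2-en-1-ol
Product: 21 [(2S,3R)-2,3-dimethyloxiran-2-yl]methanol
Conditions: Ti(OiPr)4, L-(+)-diethyl tartrate, t-BuOOH, 4 Å MS, CH2Cl2, −20 °C
Reagents that add atoms: tert-butyl hydroperoxide, CC(C)(C)OO
Why: Sharpless asymmetric epoxidation with the titanium complex of natural L-(+)-diethyl tartrate should deliver oxygen to the face that gives 2S at the carbinol-bearing epoxide carbon, and syn addition to the Z alkene fixes C3 as R, with the two methyl groups trans.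

Step 13
Reactants: 21 [(2S,3R)-2,3-dimethyloxiran-2-yl]methanol
Product: 23 (2R,3R)-2,3-dimethyloxirane-2-carboxylic acid, via epoxy aldehyde 22 (not isolated)
Conditions: RuCl3·xH2O (cat.), NaIO4, MeCN/EtOAc/H2O, rt
Reagents that add atoms: sodium periodate, [Na+].[O-]I(=O)(=O)=O; water, O
Why: Ruthenium tetroxide oxidation of the primary alcohol to the carboxylic acid, with RuO4 generated catalytically from RuCl3 and NaIO4, should leave the epoxide untouched, the C2 descriptor changing from S to R only through the priority change.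

Step 14
Reactants: 19 (1R,5S,6S)-5-hydroxy-4-oxo-6-(propan-2-yl)cyclohex-2-en-1-yl (2Z)-2-methylbut-2-enoate; 23 (2R,3R)-2,3-dimethyloxirane-2-carboxylic acid
Product: 25 (1S,5R,6R)-5-{[(2Z)-2-methylbut-2-enoyl]oxy}-2-oxo-6-(propan-2-yl)cyclohex-3-en-1-yl (2R,3R)-2,3-dimethyloxirane-2-carboxylate, via epoxy acid mixed anhydride 24 (not isolated)
Conditions: 23, 2,4,6-Cl3C6H2COCl, Et3N, THF, rt; then 19, DMAP, PhMe, rt
Reagents that add atoms: none
Why: Yamaguchi esterification through mixed anhydride 24 with DMAP should acylate the remaining free hydroxyl (O3) with the hindered, non-enolizable epoxy acid, retaining C3 and both epoxide centres, and any diastereomer arising from residual enantiomer of 23 is separable at this stage.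

Step 15
Reactants: 25 (1S,5R,6R)-5-{[(2Z)-2-methylbut-2-enoyl]oxy}-2-oxo-6-(propan-2-yl)cyclohex-3-en-1-yl (2R,3R)-2,3-dimethyloxirane-2-carboxylate
Product: 26 (1S,5R,6R)-3-(hydroxymethyl)-5-{[(2Z)-2-methylbut-2-enoyl]oxy}-2-oxo-6-(propan-2-yl)cyclohex-3-en-1-yl (2R,3R)-2,3-dimethyloxirane-2-carboxylate (CNP0293054.1)
Conditions: aq. HCHO, DMAP, THF, rt
Reagents that add atoms: formaldehyde, C=O
Why: Morita–Baylis–Hillman reaction, in which reversible conjugate addition of DMAP to C6 gives an enolate that adds to formaldehyde at C1 and then expels the amine, should install the hydroxymethyl group on the enone α-carbon without creating or disturbing a stereocentre.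

Compound list
1 | 1,1-diethoxy-2-methylpropane | CCOC(OCC)C(C)C | starting material
2 | 1-ethoxy-2-methylprop-1-ene | CCOC=C(C)C | intermediate
3 | (4R)-4-hydroxycyclohex-2-en-1-one | O[C@@H]1CCC(=O)C=C1 | starting material
4 | (4R)-4-[(1S)-2-bromo-1-ethoxy-2-methylpropoxy]cyclohex-2-en-1-one (1R acetal epimer also present) | CCO[C@H](C(C)(C)Br)O[C@@H]1CCC(=O)C=C1 | intermediate
5 | TEMPO, 2,2,6,6-tetramethylpiperidin-1-oxyl | CC1(C)CCCC(C)(C)N1[O] | starting material
6 | (4R)-4-{(1S)-1-ethoxy-2-methyl-2-[(2,2,6,6-tetramethylpiperidin-1-yl)oxy]propoxy}cyclohex-2-en-1-one | CCO[C@H](C(C)(C)ON1C(C)(C)CCCC1(C)C)O[C@@H]1CCC(=O)C=C1 | intermediate (not isolated)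
7 | (2S,3aR,4S,7aR)-2-ethoxy-3,3-dimethyl-4-[(2,2,6,6-tetramethylpiperidin-1-yl)oxy]hexahydro-1-benzofuran-5(4H)-one (cis-fused) | CCO[C@H]2O[C@@H]1CCC(=O)[C@@H](ON3C(C)(C)CCCC3(C)C)[C@@H]1C2(C)C | intermediate
8 | (2S,3aS,4S,7aR)-2-ethoxy-4-hydroxy-3,3-dimethylhexahydro-1-benzofuran-5(4H)-one | CCO[C@H]2O[C@@H]1CCC(=O)[C@@H](O)[C@@H]1C2(C)C | intermediate
9 | (2S,3aR,4S,7aR)-4-{[tert-butyl(dimethyl)silyl]oxy}-2-ethoxy-3,3-dimethylhexahydro-1-benzofuran-5(4H)-one | CCO[C@H]2O[C@@H]1CCC(=O)[C@@H](O[Si](C)(C)C(C)(C)C)[C@@H]1C2(C)C | intermediate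
10 | (3aR,4S,7aR)-4-{[tert-butyl(dimethyl)silyl]oxy}-2-hydroxy-3,3-dimethylhexahydro-1-benzofuran-5(4H)-one (both anomers) | OC2O[C@@H]1CCC(=O)[C@@H](O[Si](C)(C)C(C)(C)C)[C@@H]1C2(C)C | intermediate
11 | 2-[(1R,2S,6R)-2-{[tert-butyl(dimethyl)silyl]oxy}-6-hydroxy-3-oxocyclohexyl]-2-methylpropanal | O[C@@H]1CCC(=O)[C@@H](O[Si](C)(C)C(C)(C)C)[C@@H]1C(C)(C)C=O | intermediate (not isolated)
12 | (2S,3R,4R)-2-{[tert-butyl(dimethyl)silyl]oxy}-4-hydroxy-3-(propan-2-yl)cyclohexan-1-one | O[C@@H]1CCC(=O)[C@@H](O[Si](C)(C)C(C)(C)C)[C@@H]1C(C)C | intermediate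
13 | tert-butyl(dimethyl){[(1S,5R,6R)-6-(propan-2-yl)-2,5-bis[(trimethylsilyl)oxy]cyclohex-2-en-1-yl]oxy}silane | C[Si](C)(C)O[C@@H]1CC=C(O[Si](C)(C)C)[C@@H](O[Si](C)(C)C(C)(C)C)[C@@H]1C(C)C | intermediate (not isolated)
14 | (4R,5R,6S)-6-{[tert-butyl(dimethyl)silyl]oxy}-5-(propan-2-yl)-4-[(trimethylsilyl)oxy]cyclohex-2-en-1-one | C[Si](C)(C)O[C@@H]1C=CC(=O)[C@@H](O[Si](C)(C)C(C)(C)C)[C@@H]1C(C)C | intermediate (not isolated)
15 | (4R,5R,6S)-6-{[tert-butyl(dimethyl)silyl]oxy}-4-hydroxy-5-(propan-2-yl)cyclohex-2-en-1-one | O[C@@H]1C=CC(=O)[C@@H](O[Si](C)(C)C(C)(C)C)[C@@H]1C(C)C | intermediate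
16 | angelic acid, (2Z)-2-methylbut-2-enoic acid | C/C=C(/C)C(=O)O | starting material
17 | (2Z)-2-methylbut-2-enoic 2,4,6-trichlorobenzoic anhydride | C/C=C(/C)C(=O)OC(=O)c1c(Cl)cc(Cl)cc1Cl | intermediate (not isolated)
18 | (1R,5S,6R)-5-{[tert-butyl(dimethyl)silyl]oxy}-4-oxo-6-(propan-2-yl)cyclohex-2-en-1-yl (2Z)-2-methylbut-2-enoate | C/C=C(/C)C(=O)O[C@@H]1C=CC(=O)[C@@H](O[Si](C)(C)C(C)(C)C)[C@@H]1C(C)C | intermediate
19 | (1R,5S,6S)-5-hydroxy-4-oxo-6-(propan-2-yl)cyclohex-2-en-1-yl (2Z)-2-methylbut-2-enoate | C/C=C(/C)C(=O)O[C@@H]1C=CC(=O)[C@@H](O)[C@@H]1C(C)C | intermediate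
20 | (2Z)-2-methylbut-2-en-1-ol | C/C=C(/C)CO | intermediate
21 | [(2S,3R)-2,3-dimethyloxiran-2-yl]methanol | OC[C@]1(C)O[C@@H]1C | intermediate
22 | (2R,3R)-2,3-dimethyloxirane-2-carbaldehyde | O=C[C@]1(C)O[C@@H]1C | intermediate (not isolated)
23 | (2R,3R)-2,3-dimethyloxirane-2-carboxylic acid | OC(=O)[C@]1(C)O[C@@H]1C | intermediate
24 | (2R,3R)-2,3-dimethyloxirane-2-carboxylic 2,4,6-trichlorobenzoic anhydride | O=C(OC(=O)c1c(Cl)cc(Cl)cc1Cl)[C@]1(C)O[C@@H]1C | intermediate (not isolated)
25 | (1S,5R,6R)-5-{[(2Z)-2-methylbut-2-enoyl]oxy}-2-oxo-6-(propan-2-yl)cyclohex-3-en-1-yl (2R,3R)-2,3-dimethyloxirane-2-carboxylate | C/C=C(/C)C(=O)O[C@@H]1C=CC(=O)[C@@H](OC(=O)[C@]2(C)O[C@@H]2C)[C@@H]1C(C)C | intermediate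
26 | (1S,5R,6R)-3-(hydroxymethyl)-5-{[(2Z)-2-methylbut-2-enoyl]oxy}-2-oxo-6-(propan-2-yl)cyclohex-3-en-1-yl (2R,3R)-2,3-dimethyloxirane-2-carboxylate (CNP0293054.1) | C/C=C(/C)C(=O)O[C@@H]1C=C(CO)C(=O)[C@@H](OC(=O)[C@]2(C)O[C@@H]2C)[C@@H]1C(C)C | target

Total step count: 15. Longest linear sequence: 12 (steps 1–10, 14, 15); the epoxy acid branch (steps 11–13) joins at step 14.

Steps most likely to fail

Step 3. The nitroxide may cap the tertiary radical before ring closure and the capped reservoir may then disproportionate to an isopropenyl acetal instead of reopening. Stannyl radicals may also be consumed by the nitroxide faster than they abstract bromine, so that conversion stalls. The fallback changes the trap: setting out from 4, the same 5-exo closure is run as an oxygenative radical cyclization (Bu3SnH, dry air, PhMe, rt), in which O2 intercepts the C3 radical to give (2S,3aR,4S,7aR)-2-ethoxy-4-hydroperoxy-3,3-dimethylhexahydro-1-benzofuran-5(4H)-one F1. Reduction of its O–O bond (PPh3) gives ketol 8, where the route is rejoined and step 4 is skipped. C3 is epimerizable α to the ketone, so the trans arrangement remains reachable by equilibration.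

Step 7. The ring–chain equilibrium keeps the aldehyde concentration low, and the neopentyl-type formyl group adds slowly to rhodium, so the reaction may stall or divert to β-hydride elimination at C8. The fallback cleaves the same C–C bond by a radical instead of a metal: setting out from lactol 10, alkoxy-radical β-fragmentation under hypoiodite conditions (PhI(OAc)2, I2, CH2Cl2, visible light, rt) acts on the closed lactol and should give (1R,2R,3S)-3-{[tert-butyl(dimethyl)silyl]oxy}-2-(2-iodopropan-2-yl)-4-oxocyclohexyl formate F2. Radical deiodination (Bu3SnH, AIBN, PhH, 80 °C) then gives (1R,2R,3S)-3-{[tert-butyl(dimethyl)silyl]oxy}-4-oxo-2-(propan-2-yl)cyclohexyl formate F3, and formate methanolysis (KHCO3, MeOH, 0 °C) returns to 12.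

Step 15. Conjugate addition of the amine at the hindered C6 may be slow, giving time for amine-induced acyl migration or ester cleavage in the doubly acylated enone. The fallback builds the C1–C7 bond by cross-coupling: setting out from 25, α-iodination of the enone (I2, pyridine, CH2Cl2, rt) should give (1S,5S,6R)-3-iodo-5-{[(2Z)-2-methylbut-2-enoyl]oxy}-2-oxo-6-(propan-2-yl)cyclohex-3-en-1-yl (2R,3R)-2,3-dimethyloxirane-2-carboxylate F4 (5S only through a priority change). Stille coupling with Bu3SnCH2OH (Pd(PPh3)4, dioxane, 90 °C) then gives target 26.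

Further compounds
F1 | step 3 | (2S,3aR,4S,7aR)-2-ethoxy-4-hydroperoxy-3,3-dimethylhexahydro-1-benzofuran-5(4H)-one | CCO[C@H]2O[C@@H]1CCC(=O)[C@@H](OO)[C@@H]1C2(C)C
F2 | step 7 | (1R,2R,3S)-3-{[tert-butyl(dimethyl)silyl]oxy}-2-(2-iodopropan-2-yl)-4-oxocyclohexyl formate | O=CO[C@@H]1CCC(=O)[C@@H](O[Si](C)(C)C(C)(C)C)[C@@H]1C(C)(C)I
F3 | step 7 | (1R,2R,3S)-3-{[tert-butyl(dimethyl)silyl]oxy}-4-oxo-2-(propan-2-yl)cyclohexyl formate | O=CO[C@@H]1CCC(=O)[C@@H](O[Si](C)(C)C(C)(C)C)[C@@H]1C(C)C
F4 | step 15 | (1S,5S,6R)-3-iodo-5-{[(2Z)-2-methylbut-2-enoyl]oxy}-2-oxo-6-(propan-2-yl)cyclohex-3-en-1-yl (2R,3R)-2,3-dimethyloxirane-2-carboxylate | C/C=C(/C)C(=O)O[C@@H]1C=C(I)C(=O)[C@@H](OC(=O)[C@]2(C)O[C@@H]2C)[C@@H]1C(C)C
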